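**Assumption:** the (S)-ligand is taken to give (2R,3R)-11 by analogy with simple acyl donors; if the first run shows the opposite sense, the (R)-ligand is used and nothing else changes.

The target SMILES reads as the erythro (7″R,8″S) isomer. In the propyl acetate numbering this is (2S,3R). At the acyl (thioimide) stage the same arrangement is the anti-aldol pattern, (2R,3R).

## Retrosynthetic overview

1. Target 15 ⇐ 14 (hydrogenolysis of three benzyl ethers) ⇐ 13 (removal of the C7″ silyl ether).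
2. 13 ⇐ 11 by reductive removal of an achiral thioimide and acetylation of the freed primary alcohol; the silyl group delivered in the aldol keeps C7″–OH masked, so no diol differentiation is needed.
3. 11 ⇐ 9 + 10 by a new Ni(II)-catalysed direct anti-aldol of an α-aryloxyacetyl thioimide, which forms the C7″–C8″ bond and both stereocentres.
4. 9 ⇐ flavone acid 7 ⇐ chalcone 6 ⇐ syringaldehyde glycolate 3 + acetophenone 4.
5. Ring order: only the pyranone ring is built (step 3), before the stereocentres; all benzene rings are bought.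

## Route

Step 1
Reactants: 1 syringaldehyde; 2 ethyl bromoacetate
Product: 3 ethyl 2-(4-formyl-2,6-dimethoxyphenoxy)acetate
Conditions: K2CO3, DMF, 50 °C
Reagents that add atoms: none
Why: Williamson ether synthesis of an acidic phenol with an activated primary bromide; the aldehyde is inert to carbonate.

Step 2
Reactants: 3 ethyl 2-(4-formyl-2,6-dimethoxyphenoxy)acetate; 4 2′-hydroxy-4′,6′-bis(benzyloxy)acetophenone
Product: 6 2-{4-[(E)-3-(2,4-bis(benzyloxy)-6-hydroxyphenyl)-3-oxoprop-1-en-1-yl]-2,6-dimethoxyphenoxy}acetic acid, via potassium 2-(4-formyl-2,6-dimethoxyphenoxy)acetate 5 (not isolated)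
Conditions: KOH (10 equiv), EtOH/THF/H2O, rt, 48 h; then 1 M HCl to pH 2
Reagents that add atoms: potassium hydroxide, [K+].[OH-]
Why: The aryloxyacetate is saponified within minutes and the non-enolisable aldehyde then undergoes Claisen–Schmidt condensation with the acetophenone enolate to give the E-chalcone; benzyl ethers are stable to hydroxide.

Step 3
Reactants: 6 chalcone acid
Product: 7 2-{4-[5,7-bis(benzyloxy)-4-oxo-4H-chromen-2-yl]-2,6-dimethoxyphenoxy}acetic acid
Conditions: I2 (10 mol%), DMSO, 130 °C, 3 h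
Reagents that add atoms: none
Why: Iodine/DMSO oxidative cyclisation of a 2′-hydroxychalcone (oxa-Michael closure, then iodination and dehydroiodination with DMSO as terminal oxidant) builds the 4H-chromen-4-one ring; benzyl ethers and the acid are expected to survive.

Step 4
Reactants: 7 flavone acid; 8 1,3-thiazinane-2-thione
Product: 9 3-{2-[4-(5,7-bis(benzyloxy)-4-oxo-4H-chromen-2-yl)-2,6-dimethoxyphenoxy]acetyl}-1,3-thiazinane-2-thione
Conditions: EDC·HCl, DMAP (cat.), CH2Cl2, 0 °C to rt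
Reagents that add atoms: none
Why: Carbodiimide/DMAP (Steglich-type) N-acylation of the thione gives the achiral, chelating thioimide needed for soft enolisation.

Step 5
Reactants: 9 α-aryloxyacetyl thioimide; 10 4-(benzyloxy)-3-methoxybenzaldehyde
Product: 11 3-{(2R,3R)-3-[4-(benzyloxy)-3-methoxyphenyl]-2-[4-(5,7-bis(benzyloxy)-4-oxo-4H-chromen-2-yl)-2,6-dimethoxyphenoxy]-3-[(triisopropylsilyl)oxy]propanoyl}-1,3-thiazinane-2-thione
Conditions: [(S)-DTBM-SEGPHOS]NiCl2 (5 mol%), TIPSOTf (2.5 equiv), 2,6-lutidine (3 equiv), CH2Cl2, −20 °C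
Reagents that add atoms: triisopropylsilyl trifluoromethanesulfonate, CC(C)[Si](OS(=O)(=O)C(F)(F)F)(C(C)C)C(C)C
Why: Proposed new method: a chiral Ni(II)–bisphosphine-catalysed direct anti-aldol of an α-aryloxyacetyl thioimide, in which the S,O-chelated thioimide is soft-enolised by lutidine to a (Z)-nickel enolate with one π-face blocked by the P-aryl groups, the electron-rich aldehyde is activated by TIPSOTf as a silyloxycarbenium ion and adds through an open antiperiplanar transition state to give the anti (2R,3R) adduct (erythro, 7″R,8″S), and irreversible O-silylation turns the catalyst over; the closest known reaction type is the Ni(II)–bisphosphine-catalysed, silyl-triflate-promoted direct aldol of N-acyl thioimides with aromatic aldehydes, which has not been shown for α-aryloxy donors that build a β-O-4 aryl ether.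

Step 6
Reactants: 11 anti-aldol adduct
Product: 12 (2S,3R)-3-[4-(benzyloxy)-3-methoxyphenyl]-2-[4-(5,7-bis(benzyloxy)-4-oxo-4H-chromen-2-yl)-2,6-dimethoxyphenoxy]-3-[(triisopropylsilyl)oxy]propan-1-ol
Conditions: NaBH4, THF/H2O 4:1, 0 °C, 30 min
Reagents that add atoms: none
Why: Borohydride reductive cleavage of the highly activated N-acyl thioimide gives the primary alcohol and frees the scaffold, while the vinylogous-ester flavone carbonyl is far less electrophilic and stays; no stereocentre is touched.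

Step 7
Reactants: 12 primary alcohol
Product: 13 (2S,3R)-3-[4-(benzyloxy)-3-methoxyphenyl]-2-[4-(5,7-bis(benzyloxy)-4-oxo-4H-chromen-2-yl)-2,6-dimethoxyphenoxy]-3-[(triisopropylsilyl)oxy]propyl acetate
Conditions: Ac2O, pyridine, DMAP (cat.), CH2Cl2, 0 °C to rt
Reagents that add atoms: acetic anhydride, CC(=O)OC(C)=O
Why: DMAP-catalysed acetylation of the only free hydroxyl is regiospecific because the secondary oxygen is still a silyl ether.

Step 8
Reactants: 13 silyl ether acetate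
Product: 14 (2S,3R)-3-[4-(benzyloxy)-3-methoxyphenyl]-2-[4-(5,7-bis(benzyloxy)-4-oxo-4H-chromen-2-yl)-2,6-dimethoxyphenoxy]-3-hydroxypropyl acetate
Conditions: HF·pyridine, pyridine/THF, 0 °C to rt
Reagents that add atoms: none
Why: Fluoride-mediated desilylation under buffered, weakly acidic conditions avoids base-promoted 1,3-acetyl migration, and with the para-oxygen still benzylated the benzylic carbinol has no quinone-methide path to epimerise.

Step 9
Reactants: 14 tribenzyl ether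
Product: 15 (2S,3R)-2-[4-(5,7-dihydroxy-4-oxo-4H-chromen-2-yl)-2,6-dimethoxyphenoxy]-3-hydroxy-3-(4-hydroxy-3-methoxyphenyl)propyl acetate
Conditions: H2 (1 atm), 10% Pd/C, EtOAc/THF, rt
Reagents that add atoms: none
Why: Palladium-catalysed hydrogenolysis removes the three aryl benzyl ethers under neutral conditions that leave the acetate, the alkyl aryl ether, the flavone and both stereocentres intact.

## Compound list

1 | syringaldehyde (4-hydroxy-3,5-dimethoxybenzaldehyde) | COc1cc(C=O)cc(OC)c1O | starting material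
2 | ethyl bromoacetate | CCOC(=O)CBr | starting material
3 | ethyl 2-(4-formyl-2,6-dimethoxyphenoxy)acetate | CCOC(=O)COc1c(OC)cc(C=O)cc1OC | intermediate
4 | 1-[2-hydroxy-4,6-bis(benzyloxy)phenyl]ethan-1-one (2′-hydroxy-4′,6′-bis(benzyloxy)acetophenone) | CC(=O)c1c(O)cc(OCc2ccccc2)cc1OCc1ccccc1 | starting material
5 | potassium 2-(4-formyl-2,6-dimethoxyphenoxy)acetate | [K+].[O-]C(=O)COc1c(OC)cc(C=O)cc1OC | intermediate
6 | 2-{4-[(E)-3-(2,4-bis(benzyloxy)-6-hydroxyphenyl)-3-oxoprop-1-en-1-yl]-2,6-dimethoxyphenoxy}acetic acid | OC(=O)COc1c(OC)cc(/C=C/C(=O)c2c(O)cc(OCc3ccccc3)cc2OCc2ccccc2)cc1OC | intermediate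
7 | 2-{4-[5,7-bis(benzyloxy)-4-oxo-4H-chromen-2-yl]-2,6-dimethoxyphenoxy}acetic acid | OC(=O)COc1c(OC)cc(-c2cc(=O)c3c(OCc4ccccc4)cc(OCc4ccccc4)cc3o2)cc1OC | intermediate
8 | 1,3-thiazinane-2-thione | S=C1NCCCS1 | starting material
9 | 3-{2-[4-(5,7-bis(benzyloxy)-4-oxo-4H-chromen-2-yl)-2,6-dimethoxyphenoxy]acetyl}-1,3-thiazinane-2-thione | S=C1SCCCN1C(=O)COc1c(OC)cc(-c2cc(=O)c3c(OCc4ccccc4)cc(OCc4ccccc4)cc3o2)cc1OC | intermediate
10 | 4-(benzyloxy)-3-methoxybenzaldehyde (O-benzylvanillin) | COc1cc(C=O)ccc1OCc1ccccc1 | starting material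
11 | 3-{(2R,3R)-3-[4-(benzyloxy)-3-methoxyphenyl]-2-[4-(5,7-bis(benzyloxy)-4-oxo-4H-chromen-2-yl)-2,6-dimethoxyphenoxy]-3-[(triisopropylsilyl)oxy]propanoyl}-1,3-thiazinane-2-thione | COc1cc([C@@H](O[Si](C(C)C)(C(C)C)C(C)C)[C@H](C(=O)N2CCCSC2=S)Oc2c(OC)cc(-c3cc(=O)c4c(OCc5ccccc5)cc(OCc5ccccc5)cc4o3)cc2OC)ccc1OCc1ccccc1 | intermediate
12 | (2S,3R)-3-[4-(benzyloxy)-3-methoxyphenyl]-2-[4-(5,7-bis(benzyloxy)-4-oxo-4H-chromen-2-yl)-2,6-dimethoxyphenoxy]-3-[(triisopropylsilyl)oxy]propan-1-ol | COc1cc([C@@H](O[Si](C(C)C)(C(C)C)C(C)C)[C@H](CO)Oc2c(OC)cc(-c3cc(=O)c4c(OCc5ccccc5)cc(OCc5ccccc5)cc4o3)cc2OC)ccc1OCc1ccccc1 | intermediate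
13 | (2S,3R)-3-[4-(benzyloxy)-3-methoxyphenyl]-2-[4-(5,7-bis(benzyloxy)-4-oxo-4H-chromen-2-yl)-2,6-dimethoxyphenoxy]-3-[(triisopropylsilyl)oxy]propyl acetate | COc1cc([C@@H](O[Si](C(C)C)(C(C)C)C(C)C)[C@H](COC(C)=O)Oc2c(OC)cc(-c3cc(=O)c4c(OCc5ccccc5)cc(OCc5ccccc5)cc4o3)cc2OC)ccc1OCc1ccccc1 | intermediate
14 | (2S,3R)-3-[4-(benzyloxy)-3-methoxyphenyl]-2-[4-(5,7-bis(benzyloxy)-4-oxo-4H-chromen-2-yl)-2,6-dimethoxyphenoxy]-3-hydroxypropyl acetate | COc1cc([C@@H](O)[C@H](COC(C)=O)Oc2c(OC)cc(-c3cc(=O)c4c(OCc5ccccc5)cc(OCc5ccccc5)cc4o3)cc2OC)ccc1OCc1ccccc1 | intermediate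
15 | (2S,3R)-2-[4-(5,7-dihydroxy-4-oxo-4H-chromen-2-yl)-2,6-dimethoxyphenoxy]-3-hydroxy-3-(4-hydroxy-3-methoxyphenyl)propyl acetate (tricin 4′-O-(erythro-β-guaiacylglyceryl) ether 9″-acetate, 7″R,8″S) | COc1cc([C@@H](O)[C@H](COC(C)=O)Oc2c(OC)cc(-c3cc(=O)c4c(O)cc(O)cc4o3)cc2OC)ccc1O | target

## Summary

Total step count: 9. Longest linear sequence: 9 steps (1 to 15); all coupling partners are bought.

Three steps most likely to fail:

**Step 5 (the new aldol).** Risks are a wrong or low anti/syn ratio with the bulky aryloxy group, reversible O-silylation of the flavone carbonyl consuming TIPSOTf (hence the extra equivalent), or attack on the silylated pyrylium. The fallback uses known chemistry, sets out from 7 and comes back at 14. Acid 7 is N-acylated with (R)-4-benzyl-1,3-oxazolidin-2-one (DCC, DMAP, CH2Cl2) to give the N-acyloxazolidinone F1. An Evans boron aldol (Bu2BOTf 2.5 equiv, iPr2NEt, CH2Cl2, −78 to 0 °C, then aldehyde 10, buffered H2O2 work-up) gives the syn aldol F2 (2R,3S), with C8″ correct and C7″ epimeric. Mitsunobu inversion of the benzylic carbinol (4-nitrobenzoic acid, PPh3, DIAD, THF, 0 °C) gives the anti 4-nitrobenzoate F3. LiBH4 (THF/MeOH, 0 °C) removes the auxiliary and the benzoate together to give the erythro diol F4. CAL-B lipase with vinyl acetate in THF then acetylates only the primary hydroxyl, giving 14.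

**Step 3 (oxidative cyclisation).** Risks are partial loss of the 5-O-benzyl group to HI at 130 °C or side reactions of the free acid. The fallback sets out from 6 and comes back at 7. Chalcone 6 is closed by oxa-Michael addition alone (NaOAc, EtOH, reflux) to the racemic flavanone acid F5, which is then dehydrogenated in a separate operation (DDQ, 1,4-dioxane, reflux) to 7.

**Step 9 (global hydrogenolysis).** Risks are loss of the benzylic C7″–OH once the para-phenol is free, or saturation of the flavone C2=C3 bond. The fallback sets out from 13 and comes back at 15. Silyl ether 13 is hydrogenolysed first (H2, Pd/C, EtOAc/THF), while the benzylic oxygen is still protected, to give the triphenol silyl ether F6. The silyl group is then removed with Et3N·3HF in THF at rt to give 15.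

Further compounds

F1 | step 5 | (4R)-4-benzyl-3-{2-[4-(5,7-bis(benzyloxy)-4-oxo-4H-chromen-2-yl)-2,6-dimethoxyphenoxy]acetyl}-1,3-oxazolidin-2-one | O=C1OC[C@@H](Cc2ccccc2)N1C(=O)COc1c(OC)cc(-c2cc(=O)c3c(OCc4ccccc4)cc(OCc4ccccc4)cc3o2)cc1OC
F2 | step 5 | (4R)-4-benzyl-3-{(2R,3S)-3-[4-(benzyloxy)-3-methoxyphenyl]-2-[4-(5,7-bis(benzyloxy)-4-oxo-4H-chromen-2-yl)-2,6-dimethoxyphenoxy]-3-hydroxypropanoyl}-1,3-oxazolidin-2-one | COc1cc([C@H](O)[C@H](C(=O)N2[C@H](Cc3ccccc3)COC2=O)Oc2c(OC)cc(-c3cc(=O)c4c(OCc5ccccc5)cc(OCc5ccccc5)cc4o3)cc2OC)ccc1OCc1ccccc1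
F3 | step 5 | (1R,2R)-1-[4-(benzyloxy)-3-methoxyphenyl]-3-[(4R)-4-benzyl-2-oxo-1,3-oxazolidin-3-yl]-2-[4-(5,7-bis(benzyloxy)-4-oxo-4H-chromen-2-yl)-2,6-dimethoxyphenoxy]-3-oxopropyl 4-nitrobenzoate | COc1cc([C@@H](OC(=O)c2ccc(cc2)[N+](=O)[O-])[C@H](C(=O)N2[C@H](Cc3ccccc3)COC2=O)Oc2c(OC)cc(-c3cc(=O)c4c(OCc5ccccc5)cc(OCc5ccccc5)cc4o3)cc2OC)ccc1OCc1ccccc1
F4 | step 5 | (1R,2S)-1-[4-(benzyloxy)-3-methoxyphenyl]-2-[4-(5,7-bis(benzyloxy)-4-oxo-4H-chromen-2-yl)-2,6-dimethoxyphenoxy]propane-1,3-diol | COc1cc([C@@H](O)[C@H](CO)Oc2c(OC)cc(-c3cc(=O)c4c(OCc5ccccc5)cc(OCc5ccccc5)cc4o3)cc2OC)ccc1OCc1ccccc1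
F5 | step 3 | rac-2-{4-[5,7-bis(benzyloxy)-4-oxochroman-2-yl]-2,6-dimethoxyphenoxy}acetic acid | OC(=O)COc1c(OC)cc(C2CC(=O)c3c(OCc4ccccc4)cc(OCc4ccccc4)cc3O2)cc1OC
F6 | step 9 | (2S,3R)-2-[4-(5,7-dihydroxy-4-oxo-4H-chromen-2-yl)-2,6-dimethoxyphenoxy]-3-(4-hydroxy-3-methoxyphenyl)-3-[(triisopropylsilyl)oxy]propyl acetate | COc1cc([C@@H](O[Si](C(C)C)(C(C)C)C(C)C)[C@H](COC(C)=O)Oc2c(OC)cc(-c3cc(=O)c4c(O)cc(O)cc4o3)cc2OC)ccc1O
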